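**Retrosynthetic overview**
1. Feature: C2 of the cyclopentane carries a one-carbon group cis to the aryl ring on the neighbouring quaternary C1, and that ring has an ortho oxygen. A six-membered lactone (aryl O–C(=O)–C2) can span them, so C1, C2 and the C2 carbon are read as the C–C(=O)–C(N2) unit of a cyclohexanone.
2. Late stage: the aryl bromide comes from para-bromination of the phenol, C3=CHBr from Wittig bromomethylenation of a C3 ketone, and the C2 methyl from the lactone carbonyl (CH2OH, CH2I, CH3).
3. Key disconnection: cis-fused cyclopenta[c]chroman-4-one 12 from 2-diazo-3-hydroxy-6-aryl-6-methylcyclohexanone 10 by photochemical Wolff ring contraction (C1–C2 bond) with capture of the ketene by the phenol.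
4. Precursor: 10 from 2-diazo-1,3-dione 9 by borohydride reduction of the carbonyl remote from C1. C3 is carried as a carbinol because a ketal there would have to be set on an enolised 1,3-dione and would be expelled from any enolate used for diazo transfer. 9 comes from Claisen closure and diazo transfer on keto lactone 7, itself from asymmetric Michael addition of benzofuranone 5 to methyl vinyl ketone.
5. Ring order: benzofuranone (temporary lactone), then cyclohexane-1,3-dione, then cyclopentane and δ-lactone together in the key step, then the lactone is opened.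

Key step: step 6

Assumption: the sense of induction of the cinchona catalyst in step 3 is not predicted here; the pseudoenantiomer, quinidine- or quinine-derived, is chosen so that the (S) adduct is formed.

**Step 1**
Reactants: 1 1-bromo-2-methoxy-4-methylbenzene; 2 tert-butyl propanoate
Product: 3 tert-butyl 2-(2-methoxy-4-methylphenyl)propanoate (racemic)
Conditions: LiNCy2 (lithium dicyclohexylamide), bis(dibenzylideneacetone)palladium (2 mol %), P(t-Bu)3 (2 mol %), toluene, rt
Reagents that add atoms: none
Why: Palladium-catalysed α-arylation of the lithium ester enolate joins the aryl ring to the propanoate α-carbon, the tert-butyl ester suppressing Claisen self-condensation and the secondary product resisting a second arylation; the α-centre is racemic and is reset in step 3.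

**Step 2**
Reactants: 3 tert-butyl 2-(2-methoxy-4-methylphenyl)propanoate
Product: 5 3,6-dimethyl-1-benzofuran-2(3H)-one (racemic), via hydroxy acid 4 (not isolated)
Conditions: BBr3, CH2Cl2, −78 °C to rt; H2O; then TsOH (cat.), toluene, reflux
Reagents that add atoms: none
Why: Boron tribromide cleaves the aryl methyl ether and the tert-butyl ester, and the resulting 2-(2-hydroxyaryl)propanoic acid closes to the five-membered aryl lactone by acid-catalysed lactonisation; the α-centre stays racemic and enolisable, as step 3 requires.

**Step 3**
Reactants: 5 3,6-dimethyl-1-benzofuran-2(3H)-one; 6 methyl vinyl ketone (but-3-en-2-one)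
Product: 7 (3S)-3,6-dimethyl-3-(3-oxobutyl)-1-benzofuran-2(3H)-one
Conditions: N-[3,5-bis(trifluoromethyl)phenyl]-N′-(9-deoxy-9-epi-quinidin-9-yl or 9-deoxy-9-epi-quinin-9-yl)thiourea (10 mol %, whichever pseudoenantiomer delivers (S)-7), toluene, −20 °C
Reagents that add atoms: none
Why: Bifunctional amine–thiourea-catalysed Michael addition, in which the quinuclidine deprotonates the lactone to its aromatic benzofuran-2-olate while the thiourea binds the enone, so that the C–C bond forms on the enolate face left open in the chiral ion pair and sets the quaternary (S) centre that becomes C1 of the target.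

**Step 4**
Reactants: 7 (3S)-3,6-dimethyl-3-(3-oxobutyl)-1-benzofuran-2(3H)-one
Product: 9 (4S)-2-diazo-4-(2-hydroxy-4-methylphenyl)-4-methylcyclohexane-1,3-dione, via dione 8 (not isolated)
Conditions: LiN(SiMe3)2 (2.1 equiv), THF, −78 to 0 °C; then 4-acetamidobenzenesulfonyl azide, MeCN, 0 °C to rt; aqueous work-up
Reagents that add atoms: 4-acetamidobenzenesulfonyl azide, CC(=O)Nc1ccc(cc1)S(=O)(=O)N=[N+]=[N-]
Why: Intramolecular Claisen condensation of the kinetic methyl-ketone enolate on the aryl lactone carbonyl (phenoxide as leaving group) closes the cyclohexane-1,3-dione, and Regitz diazo transfer to its enolate in the same flask occupies C2 before the freed phenol can condense with the enolised dione; the quaternary centre is not touched.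

**Step 5**
Reactants: 9 (4S)-2-diazo-4-(2-hydroxy-4-methylphenyl)-4-methylcyclohexane-1,3-dione
Product: 10 (6S)-2-diazo-3-hydroxy-6-(2-hydroxy-4-methylphenyl)-6-methylcyclohexan-1-one (both C3 epimers)
Conditions: NaBH4, MeOH, −20 to 0 °C
Reagents that add atoms: none
Why: Borohydride reduction of a 2-diazo-1,3-diketone stops at the α-diazo-β-hydroxy ketone because the remaining carbonyl is a deactivated diazo-conjugated acyl group, and hydride attacks C1, the carbonyl remote from the quaternary carbon, which leaves on the diazo carbon only the acyl group flanked by that quaternary carbon; the new carbinol centre is not controlled and need not be, since it is oxidised in step 11.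

**Step 6**
Reactants: 10 (6S)-2-diazo-3-hydroxy-6-(2-hydroxy-4-methylphenyl)-6-methylcyclohexan-1-one
Product: 12 (3aR,9bR)-3-hydroxy-7,9b-dimethyl-2,3,3a,9b-tetrahydrocyclopenta[c]chromen-4(1H)-one (cis-fused; both C3 epimers), via ketene 11 (not isolated)
Conditions: hν (medium-pressure Hg lamp, Pyrex filter, λ > 300 nm), MeCN (0.005 M, degassed), 0 °C
Reagents that add atoms: none
Why: Light excites the s-Z-locked α-diazo ketone, N2 leaves and the C6–C1 bond shifts to C2 in the same event (Wolff rearrangement), so the quaternary carbon migrates with retention and the ring contracts to cyclopentylidene ketene 11. The closest known reaction type is the photochemical Wolff ring contraction of cyclic 2-diazo ketones with intramolecular capture of the ketene by a hydroxyl group. The cyclopentane closes by the 1,2-shift itself (new bond between the quaternary carbon and the former diazo carbon, C1–C2 of the target), and the lactone closes by 6-exo-dig addition of the phenol oxygen to the ketene carbonyl carbon followed by ketonisation of the ester enol. The new stereocentre (C3a, C2 of the target) is set in that ketonisation: the lactone tether from the aryl oxygen holds the carboxyl carbon on the aryl face of the cyclopentane, so the proton arrives on the opposite face and the fusion is cis, controlled by the quaternary centre. The step needs migration of the quaternary carbon alone and capture by the phenol alone; the diazo carbon carries a single acyl group, its other neighbour being the C3 carbinol, and the phenol reaches the ketene through a six-membered transition state whereas the C3 hydroxyl could only close a β-lactone. Direct irradiation without sensitiser or metal keeps the reaction on the concerted path and away from a carbene hydride shift from C3.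

**Step 7**
Reactants: 12 (3aR,9bR)-3-hydroxy-7,9b-dimethyl-2,3,3a,9b-tetrahydrocyclopenta[c]chromen-4(1H)-one
Product: 13 2-[(1R,2S)-3-hydroxy-2-(hydroxymethyl)-1-methylcyclopentyl]-5-methylphenol (both C3 epimers)
Conditions: LiAlH4, THF, 0 °C to rt
Reagents that add atoms: none
Why: Hydride reduction of the aryl lactone frees the phenol and turns the carboxyl carbon into the primary alcohol on C2 without touching either stereocentre, C2 no longer being α to a carbonyl.

**Step 8**
Reactants: 13 2-[(1R,2S)-3-hydroxy-2-(hydroxymethyl)-1-methylcyclopentyl]-5-methylphenol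
Product: 14 (2S,3R)-2-(hydroxymethyl)-3-[2-(methoxymethoxy)-4-methylphenyl]-3-methylcyclopentan-1-ol (both C1 epimers)
Conditions: MOMCl (1.1 equiv), K2CO3, DMF, 0 °C to rt
Reagents that add atoms: chloromethyl methyl ether, COCCl
Why: Williamson etherification of the phenoxide, the only hydroxyl acidic enough to be deprotonated by carbonate, masks the phenol so that it cannot alkylate itself on the activated CH2 in step 9 or be oxidised in step 11.

**Step 9**
Reactants: 14 (2S,3R)-2-(hydroxymethyl)-3-[2-(methoxymethoxy)-4-methylphenyl]-3-methylcyclopentan-1-ol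
Product: 15 (2R,3R)-2-(iodomethyl)-3-[2-(methoxymethoxy)-4-methylphenyl]-3-methylcyclopentan-1-ol (both C1 epimers)
Conditions: PPh3, I2, imidazole, CH2Cl2, 0 °C to rt
Reagents that add atoms: iodine, II
Why: Appel-type iodination converts the primary alcohol selectively, the ring carbinol being secondary and hindered, and the substitution at CH2 leaves the ring stereocentres untouched.

**Step 10**
Reactants: 15 (2R,3R)-2-(iodomethyl)-3-[2-(methoxymethoxy)-4-methylphenyl]-3-methylcyclopentan-1-ol
Product: 16 (2R,3R)-3-[2-(methoxymethoxy)-4-methylphenyl]-2,3-dimethylcyclopentan-1-ol (both C1 epimers)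
Conditions: Bu3SnH, AIBN (cat.), toluene (0.1 M), 80 °C
Reagents that add atoms: none
Why: Radical chain reduction of the primary iodide by the tin hydride gives the C2 methyl group under neutral conditions, which avoids oxetane formation from the 1,3-iodo alcohol, and the radical centre is not a stereocentre.

**Step 11**
Reactants: 16 (2R,3R)-3-[2-(methoxymethoxy)-4-methylphenyl]-2,3-dimethylcyclopentan-1-ol
Product: 17 (2R,3R)-3-[2-(methoxymethoxy)-4-methylphenyl]-2,3-dimethylcyclopentan-1-one
Conditions: Dess–Martin periodinane, CH2Cl2, 0 °C to rt
Reagents that add atoms: none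
Why: Dess–Martin oxidation merges both carbinol epimers into one ketone under non-basic conditions, so that the adjacent stereocentre (C2 of the target) is not enolised.

**Step 12**
Reactants: 17 (2R,3R)-3-[2-(methoxymethoxy)-4-methylphenyl]-2,3-dimethylcyclopentan-1-one
Product: 18 1-[(1R,2R,3E)-3-(bromomethylidene)-1,2-dimethylcyclopentyl]-2-(methoxymethoxy)-4-methylbenzene
Conditions: Ph3P(CH2Br)Br, KOt-Bu, THF, −78 °C; then 17, −78 °C to rt
Reagents that add atoms: (bromomethyl)triphenylphosphonium bromide, [Br-].BrC[P+](c1ccccc1)(c1ccccc1)c1ccccc1
Why: Wittig olefination with bromomethylidene-triphenylphosphorane, in which bromine should settle anti to the substituted C2 and towards the C4 methylene, the less crowded arrangement and the E geometry, while low temperature and a slight deficit of base relative to the phosphonium salt limit enolisation at C2.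

**Step 13**
Reactants: 18 1-[(1R,2R,3E)-3-(bromomethylidene)-1,2-dimethylcyclopentyl]-2-(methoxymethoxy)-4-methylbenzene
Product: 19 2-[(1R,2R,3E)-3-(bromomethylidene)-1,2-dimethylcyclopentyl]-5-methylphenol
Conditions: HCl (0.5 M in MeOH), 0 °C to rt
Reagents that add atoms: none
Why: Acid-catalysed acetal exchange with methanol removes the aryl methoxymethyl ether, run cold and dilute so that the deactivated bromoalkene is neither protonated nor attacked by the freed phenol.

**Step 14**
Reactants: 19 2-[(1R,2R,3E)-3-(bromomethylidene)-1,2-dimethylcyclopentyl]-5-methylphenol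
Product: 20 4-bromo-2-[(1R,2R,3E)-3-(bromomethylidene)-1,2-dimethylcyclopentyl]-5-methylphenol
Conditions: N-bromosuccinimide (1.0 equiv), MeCN, −20 to 0 °C
Reagents that add atoms: N-bromosuccinimide, BrN1C(=O)CCC1=O
Why: Electrophilic aromatic bromination of the phenol goes para to the hydroxyl and ortho to the methyl, the only unhindered activated position, and the electron-poor bromoalkene reacts far more slowly with the reagent.

**Compound list**
1 | 1-bromo-2-methoxy-4-methylbenzene | COc1cc(C)ccc1Br | starting material
2 | tert-butyl propanoate | CCC(=O)OC(C)(C)C | starting material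
3 | tert-butyl 2-(2-methoxy-4-methylphenyl)propanoate (racemic) | COc1cc(C)ccc1C(C)C(=O)OC(C)(C)C | intermediate
4 | 2-(2-hydroxy-4-methylphenyl)propanoic acid (racemic, not isolated) | Cc1ccc(C(C)C(=O)O)c(O)c1 | intermediate
5 | 3,6-dimethyl-1-benzofuran-2(3H)-one (racemic) | CC1C(=O)Oc2cc(C)ccc21 | intermediate
6 | methyl vinyl ketone | C=CC(C)=O | starting material
7 | (3S)-3,6-dimethyl-3-(3-oxobutyl)-1-benzofuran-2(3H)-one | Cc1ccc2c(c1)OC(=O)[C@@]2(C)CCC(C)=O | intermediate
8 | (4S)-4-(2-hydroxy-4-methylphenyl)-4-methylcyclohexane-1,3-dione (not isolated) | Cc1ccc([C@]2(C)CCC(=O)CC2=O)c(O)c1 | intermediate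
9 | (4S)-2-diazo-4-(2-hydroxy-4-methylphenyl)-4-methylcyclohexane-1,3-dione | Cc1ccc([C@]2(C)CCC(=O)C(=[N+]=[N-])C2=O)c(O)c1 | intermediate
10 | (6S)-2-diazo-3-hydroxy-6-(2-hydroxy-4-methylphenyl)-6-methylcyclohexan-1-one, both C3 epimers | Cc1ccc([C@]2(C)CCC(O)C(=[N+]=[N-])C2=O)c(O)c1 | intermediate
11 | [(5S)-2-hydroxy-5-(2-hydroxy-4-methylphenyl)-5-methylcyclopentylidene]ketene, both carbinol epimers (not isolated) | Cc1ccc([C@]2(C)CCC(O)C2=C=O)c(O)c1 | intermediate
12 | (3aR,9bR)-3-hydroxy-7,9b-dimethyl-2,3,3a,9b-tetrahydrocyclopenta[c]chromen-4(1H)-one, cis-fused, both C3 epimers | Cc1ccc2c(c1)OC(=O)[C@H]1C(O)CC[C@@]21C | intermediate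
13 | 2-[(1R,2S)-3-hydroxy-2-(hydroxymethyl)-1-methylcyclopentyl]-5-methylphenol, both C3 epimers | Cc1ccc([C@]2(C)CCC(O)[C@@H]2CO)c(O)c1 | intermediate
14 | (2S,3R)-2-(hydroxymethyl)-3-[2-(methoxymethoxy)-4-methylphenyl]-3-methylcyclopentan-1-ol, both C1 epimers | COCOc1cc(C)ccc1[C@]1(C)CCC(O)[C@@H]1CO | intermediate
15 | (2R,3R)-2-(iodomethyl)-3-[2-(methoxymethoxy)-4-methylphenyl]-3-methylcyclopentan-1-ol, both C1 epimers | COCOc1cc(C)ccc1[C@]1(C)CCC(O)[C@@H]1CI | intermediate
16 | (2R,3R)-3-[2-(methoxymethoxy)-4-methylphenyl]-2,3-dimethylcyclopentan-1-ol, both C1 epimers | COCOc1cc(C)ccc1[C@]1(C)CCC(O)[C@@H]1C | intermediate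
17 | (2R,3R)-3-[2-(methoxymethoxy)-4-methylphenyl]-2,3-dimethylcyclopentan-1-one | COCOc1cc(C)ccc1[C@]1(C)CCC(=O)[C@@H]1C | intermediate
18 | 1-[(1R,2R,3E)-3-(bromomethylidene)-1,2-dimethylcyclopentyl]-2-(methoxymethoxy)-4-methylbenzene | COCOc1cc(C)ccc1[C@]1(C)CC/C(=C\Br)[C@@H]1C | intermediate
19 | 2-[(1R,2R,3E)-3-(bromomethylidene)-1,2-dimethylcyclopentyl]-5-methylphenol | Cc1ccc([C@]2(C)CC/C(=C\Br)[C@@H]2C)c(O)c1 | intermediate
20 | 4-bromo-2-[(1R,2R,3E)-3-(bromomethylidene)-1,2-dimethylcyclopentyl]-5-methylphenol | Cc1cc(O)c([C@]2(C)CC/C(=C\Br)[C@@H]2C)cc1Br | target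

Total step count: 14. Longest linear sequence: 14 steps (from 1).

**Steps most likely to fail**

Step 6. The excited diazo ketone may leak from the concerted rearrangement into carbene chemistry (hydride shift from C3 returning the enolised dione, O–H insertion into the two free hydroxyl groups), and the ketene may be captured by the wrong hydroxyl or by a second molecule. The fallback sets out from 10. Both hydroxyl groups are silylated (t-BuMe2SiCl, imidazole, DMF) to give (6S)-2-diazo-3-(tert-butyldimethylsilyloxy)-6-[2-(tert-butyldimethylsilyloxy)-4-methylphenyl]-6-methylcyclohexan-1-one F1, so that no O–H bond is within reach of the diazo carbon. Irradiation in methanol, the classical ring contraction with an external trap, should give methyl 2-(tert-butyldimethylsilyloxy)-5-[2-(tert-butyldimethylsilyloxy)-4-methylphenyl]-5-methylcyclopentane-1-carboxylate F2, the ester enol being protonated mainly from the face away from the aryl group. Bu4NF in THF then removes both silyl groups; the freed phenoxide closes onto the neighbouring ester, helped by the quaternary centre, and any trans ester epimerises under the basic conditions before it lactonises. The fallback comes back to the route at 12.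

Step 12. The olefination may show low E/Z selectivity, and the ylide or residual alkoxide may enolise the α-branched ketone and so epimerise C2. The fallback sets out from 17. Boron-Wittig olefination with LiCH(Bpin)2, made from bis(pinacolato)borylmethane and lithium 2,2,6,6-tetramethylpiperidide in THF at −78 °C, should give 2-{(E)-[(2S,3R)-3-[2-(methoxymethoxy)-4-methylphenyl]-2,3-dimethylcyclopentylidene]methyl}-4,4,5,5-tetramethyl-1,3,2-dioxaborolane F3, with boron on the less hindered side; the geometric isomers can be separated at this stage. Bromodeboronation of the E boronate with CuBr2 in aqueous methanol proceeds with retention of the double-bond geometry. The fallback comes back to the route at 18.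

Step 3. The 3-methyl lactone is only weakly acidic, so facial selectivity in the addition may be insufficient, and reversible addition (retro-Michael) may erode it. The fallback sets out from 5 and 6. Addition catalysed by triethylamine in toluene gives racemic 3,6-dimethyl-3-(3-oxobutyl)-1-benzofuran-2(3H)-one F4, which is resolved by preparative chromatography on a chiral stationary phase. The (S) enantiomer comes back to the route as 7.

**Further compounds**
F1 | step 6 | (6S)-2-diazo-3-(tert-butyldimethylsilyloxy)-6-[2-(tert-butyldimethylsilyloxy)-4-methylphenyl]-6-methylcyclohexan-1-one, both C3 epimers | Cc1ccc([C@]2(C)CCC(O[Si](C)(C)C(C)(C)C)C(=[N+]=[N-])C2=O)c(O[Si](C)(C)C(C)(C)C)c1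
F2 | step 6 | methyl (5R)-2-(tert-butyldimethylsilyloxy)-5-[2-(tert-butyldimethylsilyloxy)-4-methylphenyl]-5-methylcyclopentane-1-carboxylate, mixture at C1 and C2 | Cc1ccc([C@]2(C)CCC(O[Si](C)(C)C(C)(C)C)C2C(=O)OC)c(O[Si](C)(C)C(C)(C)C)c1
F3 | step 12 | 2-{(E)-[(2S,3R)-3-[2-(methoxymethoxy)-4-methylphenyl]-2,3-dimethylcyclopentylidene]methyl}-4,4,5,5-tetramethyl-1,3,2-dioxaborolane | COCOc1cc(C)ccc1[C@]1(C)CC/C(=C\B2OC(C)(C)C(C)(C)O2)[C@@H]1C
F4 | step 3 | racemic 3,6-dimethyl-3-(3-oxobutyl)-1-benzofuran-2(3H)-one | CC(=O)CCC1(C)C(=O)Oc2cc(C)ccc21
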